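**Strategy**

Everything rests on cutting the C7–C11 and C11=C13 bonds of the lactone. C7 lies between the oxygen-bearing carbons C6 and C8, so a C7–C8 epoxide whose C6 oxygen carries a phosphonoacetate lets C11 reach C7 with inversion while C8 keeps its oxygen. In one operation the key step closes the γ-lactone ring (O–C12–C11–C7–C6), sets C7, frees the C8 hydroxyl and creates the exocyclic methylene by olefination of formaldehyde. Its precursor is the phosphonoacetate of an erythro trans-epoxy alcohol that already holds the C4=C5 alkene, C15 as a silyl ether, C9 as a PMB ether and C1 as a dimethyl acetal. The ten-membered carbocycle (C1–C10) is closed afterwards at C9–C10.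

Key step: step 9

Remark: atom labels follow germacranolide numbering (carbocycle C1–C10, ester carbon C14 on C10, C15 on C4, lactone carbons C11–C13 on C7); carbinol 13 is made as the racemate and resolved in step 7.

**Route**

Step 1
Reactants: 1 but-2-yne-1,4-diol
Product: 2 mono-TBDPS ether 4-(tert-butyldiphenylsilyloxy)but-2-yn-1-ol
Conditions: NaH (1.0 equiv), THF, 0 °C; TBDPSCl (1.0 equiv), rt
Reagents that add atoms: tert-butyl(chloro)diphenylsilane, CC(C)(C)[Si](Cl)(c1ccccc1)c1ccccc1
Why: O-Silylation of the monosodium alkoxide of a symmetrical diol favours the monoether, and TBDPS is chosen for C15 because it must outlast the acidic acetal cleavage of step 11 and leave last.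

Step 2
Reactants: 2 mono-TBDPS ether 4-(tert-butyldiphenylsilyloxy)but-2-yn-1-ol
Product: 4 (Z)-4-(tert-butyldiphenylsilyloxy)-3-iodobut-2-en-1-ol, via cyclic sodium alkenylaluminate 3 (not isolated)
Conditions: NaAlH2(OCH2CH2OMe)2 (1.5 equiv), THF, 0 °C → rt; EtOAc, then I2, −78 → 0 °C
Reagents that add atoms: iodine, [I][I]
Why: Hydroxyl-directed trans-hydroalumination of the propargylic alcohol puts hydride on C5 and aluminium on C4 inside a five-membered alanate, and iododealumination with retention leaves iodine cis to the C6 carbinol carbon.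

Step 3
Reactants: 4 (Z)-4-(tert-butyldiphenylsilyloxy)-3-iodobut-2-en-1-ol; 5 acrolein dimethyl acetal
Product: 7 (E)-3-[(tert-butyldiphenylsilyloxy)methyl]-6,6-dimethoxyhex-2-en-1-ol, via B-(3,3-dimethoxypropyl)-9-BBN 6 (not isolated)
Conditions: 5, 9-BBN-H, THF, 0 °C → rt; then 4, PdCl2(dppf) (5 mol %), AsPh3, Cs2CO3, DMF/H2O, rt
Reagents that add atoms: none
Why: Anti-Markovnikov hydroboration followed by B-alkyl Suzuki–Miyaura coupling replaces iodine with retention, so the C3–C1 chain ends up cis to C6 and C15 trans to it, which is the C4=C5 geometry of the target.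

Step 4
Reactants: 7 (E)-3-[(tert-butyldiphenylsilyloxy)methyl]-6,6-dimethoxyhex-2-en-1-ol
Product: 8 (E)-3-[(tert-butyldiphenylsilyloxy)methyl]-6,6-dimethoxyhex-2-enal
Conditions: MnO2 (excess), CH2Cl2, rt
Reagents that add atoms: none
Why: Allylic alcohol oxidation with MnO2 is neutral and heterogeneous, so neither the alkene geometry nor the acetal is disturbed.

Step 5
Reactants: 9 propargyl alcohol
Product: 10 PMB propargyl ether (1-methoxy-4-[(prop-2-ynyloxy)methyl]benzene)
Conditions: NaH, PMBCl, Bu4NI (cat.), THF/DMF, 0 °C → rt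
Reagents that add atoms: 4-methoxybenzyl chloride, COc1ccc(CCl)cc1
Why: Williamson etherification of the alkoxide; PMB is chosen for C9 because, unlike a silyl group, it cannot migrate to the neighbouring C8 alkoxide formed in step 9.

Step 6
Reactants: 8 (E)-3-[(tert-butyldiphenylsilyloxy)methyl]-6,6-dimethoxyhex-2-enal; 10 PMB propargyl ether
Product: 13 rac-(2E,5E)-6-[(tert-butyldiphenylsilyloxy)methyl]-9,9-dimethoxy-1-(4-methoxybenzyloxy)nona-2,5-dien-4-ol, via alkenylzirconocene chloride 11 (not isolated), via alkenyl(methyl)zinc 12 (not isolated)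
Conditions: 10, Cp2Zr(H)Cl, CH2Cl2, rt; Me2Zn, toluene, −65 °C; then 8, 0 °C
Reagents that add atoms: none
Why: Syn hydrozirconation places the metal on the terminal carbon, and the (E)-alkenylzinc obtained by transmetalation adds 1,2 to the enal (Wipf alkenylation) to form the C6–C7 bond; C6 arises racemic and is resolved in step 7.

Step 7
Reactants: 13 rac-(2E,5E)-6-[(tert-butyldiphenylsilyloxy)methyl]-9,9-dimethoxy-1-(4-methoxybenzyloxy)nona-2,5-dien-4-ol
Product: 14 erythro epoxy alcohol (1R,2E)-3-[(tert-butyldiphenylsilyloxy)methyl]-6,6-dimethoxy-1-{(2R,3R)-3-[(4-methoxybenzyloxy)methyl]oxiran-2-yl}hex-2-en-1-ol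
Conditions: Ti(OiPr)4 (0.2 equiv), D-(−)-DIPT (0.25 equiv), t-BuOOH (0.6 equiv), 4 Å MS, CH2Cl2, −20 °C
Reagents that add atoms: tert-butyl hydroperoxide, CC(C)(C)OO
Why: Sharpless kinetic-resolution epoxidation: with the D-tartrate the (S)-configured carbinol is the fast-reacting enantiomer at its (E)-disubstituted C7=C8 arm and should give the erythro (anti) trans-epoxide, whereas for this enantiomer the C4=C5 arm is the mismatched one and is further retarded by its cis C3 substituent; the (R)-alcohol is left behind.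

Step 8
Reactants: 14 erythro epoxy alcohol; 15 diethylphosphonoacetic acid
Product: 16 (1R,2E)-3-[(tert-butyldiphenylsilyloxy)methyl]-6,6-dimethoxy-1-{(2R,3R)-3-[(4-methoxybenzyloxy)methyl]oxiran-2-yl}hex-2-en-1-yl 2-(diethoxyphosphoryl)acetate
Conditions: DCC, DMAP (cat.), CH2Cl2, 0 °C → rt
Reagents that add atoms: none
Why: Steglich esterification acylates the secondary C6 hydroxyl under neutral conditions that leave the adjacent epoxide intact and attaches C11–C12 to the C6 oxygen.

Step 9
Reactants: 16 phosphonoacetate of the erythro trans-epoxy alcohol; 17 formaldehyde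
Product: 19 (4R,5R)-5-{(1E)-2-[(tert-butyldiphenylsilyloxy)methyl]-5,5-dimethoxypent-1-en-1-yl}-4-[(1S)-1-hydroxy-2-(4-methoxybenzyloxy)ethyl]-3-methylideneoxolan-2-one, via α-phosphono lactone 18 (not isolated)
Conditions: NaH (1.05 equiv), THF (0.02 M), 0 → 50 °C; then CH2O (THF solution from cracked (CH2O)n), −20 °C → rt
Reagents that add atoms: none
Why: NaH forms the phosphonate-stabilised carbanion at C11, which attacks C7 from the side opposite the C7–O bond of the epoxide and closes the lactone ring O–C12–C11–C7–C6 by a 5-exo-tet ring closure; the C8 alkoxide set free is quenched by the much more acidic α-phosphono lactone C–H of 18, and the carbanion formed in this way olefinates formaldehyde (Horner–Wadsworth–Emmons) to give C11=C13 with loss of sodium diethyl phosphate. The closest known reactions are the base-induced opening of epoxides by ester-tethered stabilised carbanions to γ-lactones and the formaldehyde olefination of α-phosphono-γ-butyrolactones; running them one after the other in the same flask is the only extension. The one new stereocentre, C7, is controlled by SN2 inversion at the epoxide carbon whose configuration was set by the tartrate in step 7, and because the epoxy alcohol is erythro this inversion gives the trans-fused lactone (H6 and H7 anti) with C8 keeping its oxygen and configuration. The step needs C-alkylation at C7 rather than O-alkylation or 6-endo attack at C8; the soft carbanion, the short three-atom tether from O6 and the collinear backside trajectory, which this tether allows only at C7, secure it, and the doubly stabilised anion is too weakly basic to trigger a Claisen-type shift of the allylic ester. The C9 oxygen is deliberately a PMB ether and not a silyl ether, so that nothing can migrate to the transient C8 alkoxide and the C8 hydroxyl emerges as the only free one.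

Step 10
Reactants: 19 α-methylene lactone with free C8 hydroxyl
Product: 20 (1S)-1-{(2R,3S)-2-[(1E)-2-[(tert-butyldiphenylsilyloxy)methyl]-5,5-dimethoxypent-1-en-1-yl]-4-methylidene-5-oxooxolan-3-yl}-2-(4-methoxybenzyloxy)ethyl 2-methylpropanoate
Conditions: (i-PrCO)2O, pyridine, DMAP (cat.), CH2Cl2, 0 °C → rt
Reagents that add atoms: isobutyric anhydride, CC(C)C(=O)OC(=O)C(C)C
Why: DMAP-catalysed acylation of the only free hydroxyl (C8) installs the isobutyrate of the target without touching the stereocentre.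

Step 11
Reactants: 20 C8 isobutyrate
Product: 21 (1S)-1-{(2R,3S)-2-[(1E)-2-[(tert-butyldiphenylsilyloxy)methyl]-5-oxopent-1-en-1-yl]-4-methylidene-5-oxooxolan-3-yl}-2-(4-methoxybenzyloxy)ethyl 2-methylpropanoate
Conditions: PPTS, acetone/H2O (9:1), 45 °C
Reagents that add atoms: water, O
Why: Acid-catalysed hydrolysis of the dimethyl acetal unveils the C1 aldehyde in one step, and the mild pyridinium acid should spare the TBDPS and PMB ethers, the esters and the allylic lactone.

Step 12
Reactants: 21 C1 aldehyde; 22 methyl (triphenylphosphoranylidene)acetate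
Product: 24 methyl (2Z,6E)-6-[(tert-butyldiphenylsilyloxy)methyl]-2-iodo-7-{(2R,3S)-3-[(1S)-2-(4-methoxybenzyloxy)-1-(2-methylpropanoyloxy)ethyl]-4-methylidene-5-oxooxolan-2-yl}hepta-2,6-dienoate, via iodo ylide 23 (not isolated)
Conditions: 22, NIS, CH2Cl2, −20 °C; then 21, −20 °C → rt
Reagents that add atoms: N-iodosuccinimide, O=C1CCC(=O)N1I
Why: Wittig olefination with the stabilised α-iodo ylide made by iodination of 22 should give mainly the (Z)-α-iodo enoate (iodine cis to C2, ester trans to it), which brings in C10 and C14 under conditions mild enough for the α-methylene lactone.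

Step 13
Reactants: 24 (Z)-α-iodo enoate
Product: 25 methyl (2Z,6E)-6-[(tert-butyldiphenylsilyloxy)methyl]-7-{(2R,3S)-3-[(1S)-2-hydroxy-1-(2-methylpropanoyloxy)ethyl]-4-methylidene-5-oxooxolan-2-yl}-2-iodohepta-2,6-dienoate
Conditions: DDQ, CH2Cl2/pH 7 buffer, 0 °C
Reagents that add atoms: none
Why: Oxidative PMB cleavage by DDQ (hydride abstraction to the benzylic oxocarbenium ion, then hydrolysis) is orthogonal to the silyl ether, the alkenyl iodide and the esters, and the buffered medium keeps the isobutyrate on O8.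

Step 14
Reactants: 25 C9 alcohol
Product: 26 methyl (2Z,6E)-6-[(tert-butyldiphenylsilyloxy)methyl]-2-iodo-7-{(2R,3S)-4-methylidene-3-[(1S)-1-(2-methylpropanoyloxy)-2-oxoethyl]-5-oxooxolan-2-yl}hepta-2,6-dienoate
Conditions: Dess–Martin periodinane, NaHCO3, CH2Cl2, 0 °C → rt
Reagents that add atoms: none
Why: Dess–Martin oxidation under buffered, non-basic conditions gives the α-acyloxy aldehyde without epimerising C8; the aldehyde is used directly.

Step 15
Reactants: 26 C9 aldehyde bearing the (Z)-α-iodo enoate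
Product: 27 methyl (1(10)E,4E,6R,7S,8S,9S)-15-(tert-butyldiphenylsilyloxy)-9-hydroxy-8-(2-methylpropanoyloxy)germacra-1(10),4,11(13)-trien-12,6-olid-14-oate
Conditions: CrCl2 (10 equiv), NiCl2 (2 mol %), DMSO (3 mM), rt
Reagents that add atoms: none
Why: Intramolecular Nozaki–Hiyama–Kishi reaction: zerovalent nickel inserts into the C10–I bond, the alkenyl group passes to trivalent chromium and adds to the C9 aldehyde, which should close the ten-membered ring with retention of the C1=C10 geometry; C9 is set under substrate control by the conformation of the closing ring, and the 9S epimer (O9 syn to O8) is the one carried on.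

Step 16
Reactants: 27 macrocyclic C9 alcohol
Product: 28 methyl (1(10)E,4E,6R,7S,8S,9S)-9-acetoxy-15-(tert-butyldiphenylsilyloxy)-8-(2-methylpropanoyloxy)germacra-1(10),4,11(13)-trien-12,6-olid-14-oate
Conditions: Ac2O, pyridine, DMAP (cat.), CH2Cl2, 0 °C
Reagents that add atoms: acetic anhydride, CC(=O)OC(C)=O
Why: DMAP-catalysed acetylation of the secondary allylic C9 hydroxyl is fast at 0 °C, which forestalls acyl migration between O8 and O9.

Step 17
Reactants: 28 C9 acetate with C15 silyl ether
Product: 29 methyl (1(10)E,4E,6R,7S,8S,9S)-9-acetoxy-15-hydroxy-8-(2-methylpropanoyloxy)germacra-1(10),4,11(13)-trien-12,6-olid-14-oate (CNP0242134.2)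
Conditions: HF·pyridine, pyridine/THF, 0 °C → rt
Reagents that add atoms: none
Why: Fluoride-induced cleavage of the primary TBDPS ether under buffered conditions should liberate the C15 alcohol without hydrolysing the esters or adding to the α-methylene lactone.

**Compound list**

1 | but-2-yne-1,4-diol | OCC#CCO | starting material
2 | 4-(tert-butyldiphenylsilyloxy)but-2-yn-1-ol | OCC#CCO[Si](c1ccccc1)(c1ccccc1)C(C)(C)C | intermediate
3 | cyclic sodium alkenylaluminate (sodium 2,2-bis(2-methoxyethoxy)-3-[(tert-butyldiphenylsilyloxy)methyl]-2,5-dihydro-1,2-oxaaluminol-2-uide) | [Na+].COCCO[Al-]1(OCCOC)OCC=C1CO[Si](c2ccccc2)(c3ccccc3)C(C)(C)C | intermediate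
4 | (Z)-4-(tert-butyldiphenylsilyloxy)-3-iodobut-2-en-1-ol | OC/C=C(\I)CO[Si](c1ccccc1)(c1ccccc1)C(C)(C)C | intermediate
5 | acrolein dimethyl acetal (3,3-dimethoxyprop-1-ene) | C=CC(OC)OC | starting material
6 | B-(3,3-dimethoxypropyl)-9-BBN | COC(OC)CCB1C2CCCC1CCC2 | intermediate
7 | (E)-3-[(tert-butyldiphenylsilyloxy)methyl]-6,6-dimethoxyhex-2-en-1-ol | OC/C=C(/CO[Si](c1ccccc1)(c1ccccc1)C(C)(C)C)CCC(OC)OC | intermediate
8 | (E)-3-[(tert-butyldiphenylsilyloxy)methyl]-6,6-dimethoxyhex-2-enal | O=C/C=C(/CO[Si](c1ccccc1)(c1ccccc1)C(C)(C)C)CCC(OC)OC | intermediate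
9 | propargyl alcohol | C#CCO | starting material
10 | PMB propargyl ether (1-methoxy-4-[(prop-2-ynyloxy)methyl]benzene) | C#CCOCc1ccc(OC)cc1 | intermediate
11 | (E)-[3-(4-methoxybenzyloxy)prop-1-enyl]zirconocene chloride | COc1ccc(COC/C=C/[Zr](Cl)(C2C=CC=C2)C2C=CC=C2)cc1 | intermediate
12 | (E)-[3-(4-methoxybenzyloxy)prop-1-enyl](methyl)zinc | COc1ccc(COC/C=C/[Zn]C)cc1 | intermediate
13 | rac-(2E,5E)-6-[(tert-butyldiphenylsilyloxy)methyl]-9,9-dimethoxy-1-(4-methoxybenzyloxy)nona-2,5-dien-4-ol | COc1ccc(COC/C=C/C(O)/C=C(/CO[Si](c2ccccc2)(c2ccccc2)C(C)(C)C)CCC(OC)OC)cc1 | intermediate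
14 | (1R,2E)-3-[(tert-butyldiphenylsilyloxy)methyl]-6,6-dimethoxy-1-{(2R,3R)-3-[(4-methoxybenzyloxy)methyl]oxiran-2-yl}hex-2-en-1-ol (erythro, trans-epoxide) | O[C@H](/C=C(/CO[Si](c1ccccc1)(c1ccccc1)C(C)(C)C)CCC(OC)OC)[C@H]2O[C@@H]2COCc3ccc(OC)cc3 | intermediate
15 | diethylphosphonoacetic acid | OC(=O)CP(=O)(OCC)OCC | starting material
16 | (1R,2E)-3-[(tert-butyldiphenylsilyloxy)methyl]-6,6-dimethoxy-1-{(2R,3R)-3-[(4-methoxybenzyloxy)methyl]oxiran-2-yl}hex-2-en-1-yl 2-(diethoxyphosphoryl)acetate | CCOP(=O)(OCC)CC(=O)O[C@H](/C=C(/CO[Si](c1ccccc1)(c1ccccc1)C(C)(C)C)CCC(OC)OC)[C@H]2O[C@@H]2COCc3ccc(OC)cc3 | intermediate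
17 | formaldehyde (supplied as paraformaldehyde) | C=O | starting material
18 | diethyl {(4R,5R)-5-[(1E)-2-[(tert-butyldiphenylsilyloxy)methyl]-5,5-dimethoxypent-1-en-1-yl]-4-[(1S)-1-hydroxy-2-(4-methoxybenzyloxy)ethyl]-2-oxooxolan-3-yl}phosphonate (sodium salt in the flask, C11 unassigned) | CCOP(=O)(OCC)C1C(=O)O[C@H](/C=C(/CO[Si](c2ccccc2)(c2ccccc2)C(C)(C)C)CCC(OC)OC)[C@H]1[C@H](O)COCc3ccc(OC)cc3 | intermediate
19 | (4R,5R)-5-{(1E)-2-[(tert-butyldiphenylsilyloxy)methyl]-5,5-dimethoxypent-1-en-1-yl}-4-[(1S)-1-hydroxy-2-(4-methoxybenzyloxy)ethyl]-3-methylideneoxolan-2-one | C=C1C(=O)O[C@H](/C=C(/CO[Si](c2ccccc2)(c2ccccc2)C(C)(C)C)CCC(OC)OC)[C@H]1[C@H](O)COCc3ccc(OC)cc3 | intermediate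
20 | (1S)-1-{(2R,3S)-2-[(1E)-2-[(tert-butyldiphenylsilyloxy)methyl]-5,5-dimethoxypent-1-en-1-yl]-4-methylidene-5-oxooxolan-3-yl}-2-(4-methoxybenzyloxy)ethyl 2-methylpropanoate | C=C1C(=O)O[C@H](/C=C(/CO[Si](c2ccccc2)(c2ccccc2)C(C)(C)C)CCC(OC)OC)[C@H]1[C@H](OC(=O)C(C)C)COCc3ccc(OC)cc3 | intermediate
21 | (1S)-1-{(2R,3S)-2-[(1E)-2-[(tert-butyldiphenylsilyloxy)methyl]-5-oxopent-1-en-1-yl]-4-methylidene-5-oxooxolan-3-yl}-2-(4-methoxybenzyloxy)ethyl 2-methylpropanoate | C=C1C(=O)O[C@H](/C=C(/CO[Si](c2ccccc2)(c2ccccc2)C(C)(C)C)CCC=O)[C@H]1[C@H](OC(=O)C(C)C)COCc3ccc(OC)cc3 | intermediate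
22 | methyl (triphenylphosphoranylidene)acetate | COC(=O)C=P(c1ccccc1)(c1ccccc1)c1ccccc1 | starting material
23 | methyl iodo(triphenylphosphoranylidene)acetate | COC(=O)C(I)=P(c1ccccc1)(c1ccccc1)c1ccccc1 | intermediate
24 | methyl (2Z,6E)-6-[(tert-butyldiphenylsilyloxy)methyl]-2-iodo-7-{(2R,3S)-3-[(1S)-2-(4-methoxybenzyloxy)-1-(2-methylpropanoyloxy)ethyl]-4-methylidene-5-oxooxolan-2-yl}hepta-2,6-dienoate | C=C1C(=O)O[C@H](/C=C(/CO[Si](c2ccccc2)(c2ccccc2)C(C)(C)C)CC/C=C(\I)C(=O)OC)[C@H]1[C@H](OC(=O)C(C)C)COCc3ccc(OC)cc3 | intermediate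
25 | methyl (2Z,6E)-6-[(tert-butyldiphenylsilyloxy)methyl]-7-{(2R,3S)-3-[(1S)-2-hydroxy-1-(2-methylpropanoyloxy)ethyl]-4-methylidene-5-oxooxolan-2-yl}-2-iodohepta-2,6-dienoate | C=C1C(=O)O[C@H](/C=C(/CO[Si](c2ccccc2)(c2ccccc2)C(C)(C)C)CC/C=C(\I)C(=O)OC)[C@H]1[C@H](OC(=O)C(C)C)CO | intermediate
26 | methyl (2Z,6E)-6-[(tert-butyldiphenylsilyloxy)methyl]-2-iodo-7-{(2R,3S)-4-methylidene-3-[(1S)-1-(2-methylpropanoyloxy)-2-oxoethyl]-5-oxooxolan-2-yl}hepta-2,6-dienoate | C=C1C(=O)O[C@H](/C=C(/CO[Si](c2ccccc2)(c2ccccc2)C(C)(C)C)CC/C=C(\I)C(=O)OC)[C@H]1[C@H](OC(=O)C(C)C)C=O | intermediate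
27 | methyl (1(10)E,4E,6R,7S,8S,9S)-15-(tert-butyldiphenylsilyloxy)-9-hydroxy-8-(2-methylpropanoyloxy)germacra-1(10),4,11(13)-trien-12,6-olid-14-oate | C=C1C(=O)O[C@@H]2/C=C(/CO[Si](c3ccccc3)(c3ccccc3)C(C)(C)C)CC/C=C(/C(=O)OC)[C@H](O)[C@@H](OC(=O)C(C)C)[C@@H]12 | intermediate
28 | methyl (1(10)E,4E,6R,7S,8S,9S)-9-acetoxy-15-(tert-butyldiphenylsilyloxy)-8-(2-methylpropanoyloxy)germacra-1(10),4,11(13)-trien-12,6-olid-14-oate | C=C1C(=O)O[C@@H]2/C=C(/CO[Si](c3ccccc3)(c3ccccc3)C(C)(C)C)CC/C=C(/C(=O)OC)[C@H](OC(C)=O)[C@@H](OC(=O)C(C)C)[C@@H]12 | intermediate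
29 | methyl (1(10)E,4E,6R,7S,8S,9S)-9-acetoxy-15-hydroxy-8-(2-methylpropanoyloxy)germacra-1(10),4,11(13)-trien-12,6-olid-14-oate (CNP0242134.2) | C=C1C(=O)O[C@@H]2/C=C(/CO)CC/C=C(/C(=O)OC)[C@H](OC(C)=O)[C@@H](OC(=O)C(C)C)[C@@H]12 | target

**Step count and risks**

Total steps: 17. Longest linear sequence: 16 (steps 1–4 and 6–17; step 5 is a one-step side branch).

Steps most likely to fail:

1. Step 9. The cascade can leave its path at two points. The ambident anion may alkylate on oxygen or open the epoxide at C8 (6-endo). The transient C8 alkoxide may attack C12 (lactone migration to O8) or phosphorus before the proton shift. Fallback, stepwise and with the C8 oxygen capped before the olefination: setting out from 16, the ring closure is run alone (NaH, THF, then NH4Cl quench) and the α-phosphono lactone 18 is isolated. Its C8 hydroxyl is acylated with isobutyric anhydride, pyridine and DMAP to give the α-phosphono lactone isobutyrate F1. F1 is then olefinated under the classical two-phase conditions (K2CO3, aqueous CH2O, THF, 0 °C), which gives 20 directly, and the route is rejoined at 20.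

2. Step 15. Facial selection at C9 during ring closure may favour the wrong epimer, since the acyclic Felkin–Anh preference of an α-acyloxy aldehyde points to O9 anti to O8. Slow closure of the strained ring may also allow reduction of the C–I bond or loss of the C1=C10 geometry through an O-bound allenoate form of the alkenylchromium. Fallback, in which C9 is set by reduction and no longer by C–C bond formation: setting out from 26, the ring is closed without regard to the C9 outcome to give the C9 epimer F2 (alone or mixed with 27). Dess–Martin oxidation gives the C9 ketone F3. Reagent-controlled reduction of this alkenyl ketone with (S)-2-methyl-CBS-oxazaborolidine and catecholborane (toluene, −78 °C) is expected to give 27, where the route is rejoined; the alkenyl group acts as the large substituent, and the Felkin–Anh preference of the α-acyloxy ketone for the 8,9-syn alcohol points the same way.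

3. Step 7. Site selection between the two allylic alkenes (epoxidation of the more electron-rich C4=C5 arm) or enantiomer discrimination may be insufficient, and half of the material is lost by design. Fallback by nucleophilic epoxidation: setting out from 13, MnO2 oxidation gives the cross-conjugated dienone F4. Catalytic asymmetric epoxidation with La(OiPr)3, BINOL (the enantiomer giving the 7S,8R epoxide, expected to be R), Ph3As=O and t-BuOOH (4 Å MS, THF, rt) should attack only the β-monosubstituted C7=C8 enone arm and give the trans-epoxy enone F5. Chelation-controlled reduction with Zn(BH4)2 (Et2O, −20 °C) should give the erythro epoxy alcohol 14, where the route is rejoined; both enantiomers of 13 converge.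

**Further compounds**

F1 | step 9 | (1S)-1-{(2R,3S)-4-(diethoxyphosphoryl)-2-[(1E)-2-[(tert-butyldiphenylsilyloxy)methyl]-5,5-dimethoxypent-1-en-1-yl]-5-oxooxolan-3-yl}-2-(4-methoxybenzyloxy)ethyl 2-methylpropanoate | CCOP(=O)(OCC)C1C(=O)O[C@H](/C=C(/CO[Si](c2ccccc2)(c2ccccc2)C(C)(C)C)CCC(OC)OC)[C@H]1[C@H](OC(=O)C(C)C)COCc3ccc(OC)cc3
F2 | step 15 | methyl (1(10)E,4E,6R,7S,8S,9R)-15-(tert-butyldiphenylsilyloxy)-9-hydroxy-8-(2-methylpropanoyloxy)germacra-1(10),4,11(13)-trien-12,6-olid-14-oate (C9 epimer of 27) | C=C1C(=O)O[C@@H]2/C=C(/CO[Si](c3ccccc3)(c3ccccc3)C(C)(C)C)CC/C=C(/C(=O)OC)[C@@H](O)[C@@H](OC(=O)C(C)C)[C@@H]12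
F3 | step 15 | methyl (1(10)E,4E,6R,7S,8S)-15-(tert-butyldiphenylsilyloxy)-8-(2-methylpropanoyloxy)-9-oxogermacra-1(10),4,11(13)-trien-12,6-olid-14-oate | C=C1C(=O)O[C@@H]2/C=C(/CO[Si](c3ccccc3)(c3ccccc3)C(C)(C)C)CC/C=C(/C(=O)OC)C(=O)[C@@H](OC(=O)C(C)C)[C@@H]12
F4 | step 7 | (2E,5E)-6-[(tert-butyldiphenylsilyloxy)methyl]-9,9-dimethoxy-1-(4-methoxybenzyloxy)nona-2,5-dien-4-one | COc1ccc(COC/C=C/C(=O)/C=C(/CO[Si](c2ccccc2)(c2ccccc2)C(C)(C)C)CCC(OC)OC)cc1
F5 | step 7 | (2E)-3-[(tert-butyldiphenylsilyloxy)methyl]-6,6-dimethoxy-1-{(2S,3R)-3-[(4-methoxybenzyloxy)methyl]oxiran-2-yl}hex-2-en-1-one | O=C(/C=C(/CO[Si](c1ccccc1)(c1ccccc1)C(C)(C)C)CCC(OC)OC)[C@H]2O[C@@H]2COCc3ccc(OC)cc3
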